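(The data stem from a simulated flask for substances that don't exist; scatter was added.)

The meeting opened on the cold run.

| flask | starting material | second substrate | free enzyme | temperature | remark | time |
|---|---|---|---|---|---|---|
| Thursday's | 0.10 M | 0.13 M | 36 µM | −20 °C | run made earlier |  |
| Wednesday's | 0.10 M | 0.13 M | 140 µM | 13 °C | run made earlier |  |
| north | 0.10 M | 0.130 M | 71 µM | −5 °C |  | 20 h |
| north-east | 0.10 M | 0.130 M | 71 µM | 25 °C |  | 20 h |
| south | 0.10 M | 0.130 M | 71 µM | −35 °C |  | 20 h |

- Thursday's (time / h: target / %, starting material / %): 12.0: 0.6, 99.7; 25.0: 0.9, 99.3; 40.0: 1.1, 98.9; 48.0: 1.4, 98.2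
- Wednesday's (time / h: target / %, starting material / %): 2.50: 9.5, 90.8; 5.00: 17.7, 82.0; 8.00: 27.5, 72.5; 10.0: 34.0, 66.8

(standard deviation of a reading: 0.3 percentage points)

- the earlier runs were read with a standard deviation of 0.3 percentage points

1. the flask with the highest amount of target, in percent of the starting material charged ("all alike" if they lie within 1.5 percentage points) (north / north-east / south / all alike)
2. final target, as a percentage of the starting material charged, in north
3. final target, as a percentage of the starting material charged, in north-east
4. final target, as a percentage of the starting material charged, in south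

The first speaker proposed to hold all flasks against one quantity. Wednesday's last reading gave 24.3 h⁻¹ of what she called the hourly turnover (the turnover frequency): target formed per hour, on average over the run, per free enzyme charged. Thursday's last reading gave 0.810 h⁻¹.

The second speaker objected that starting material falls during a run, so that a turnover read at one time might not carry to another. The first speaker answered that, in Wednesday's run, the fall could be treated as a correction. Wednesday's first reading gave 27.1 h⁻¹, so the turnover read lower by 10.5% at the last reading, when starting material stood at 66.8%. Target in percent of the charge could therefore be estimated as turnover times [free enzyme] times time, divided by the [starting material] charged, but the correction of that size was told of Wednesday's run and not carried to the other flasks.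

The reckoning put to the meeting used 71 µM and 20 h. North, at −5 °C, lies between Thursday's −20 °C and Wednesday's 13 °C, so its target was bracketed by 1.15% and 34.5%. South is colder, so it was expected below the first figure. North-east is warmer, so it was expected above the second, provided the enzyme lasted.

The forecast, which assumed rate proportional to enzyme, committed to single figures where this reckoning gave a bracket. It named north-east and gave 6.4% for north (4.5% to 9%), 64% for north-east (45% to 74%) and 0.2% for south (0.05% to 0.6%), with the caution: “enzyme deactivation there is possible”.

North-east gave 50.7%, north 8.28% and south 0.151%.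

    starting material + free enzyme ⇌ starting complex (K = 4.60 M⁻¹, k = 71000 M⁻¹ h⁻¹, Ea = 47.0 kJ mol⁻¹, ΔH = −2.00 kJ mol⁻¹)
    second substrate + starting complex ⇌ ternary complex (K = 12.0 M⁻¹, k = 53000 M⁻¹ h⁻¹, Ea = 39.0 kJ mol⁻¹, ΔH = −68.0 kJ mol⁻¹)
    ternary complex → free enzyme + target (k = 180 h⁻¹, Ea = 73.0 kJ mol⁻¹)
    free enzyme → unfolded enzyme (k = 0.0110 h⁻¹, Ea = 189 kJ mol⁻¹)
    2 starting complex ⇌ resting dimer, settled at all times (K = 12000 M⁻¹, ΔH = −55.0 kJ mol⁻¹)
    (constants at 25 °C)

At 20.0 h, north-east held 11.7% of its catalyst charge as unfolded enzyme. Its hourly turnover over the run came to 35.7 h⁻¹, above Wednesday's 24.3 h⁻¹. The neighbouring flask, a repeat of south at −10 °C, gave 4.69% of target, which is a turnover of 3.30 h⁻¹, or 4.07 times Thursday's.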